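**Assumption:** the target has no stereocentre and is achiral, so there is no enantiomer to select and no stereochemistry to set; the route below gives the one structure in the SMILES.

## Retrosynthetic overview

1. Verbenachalcone ← global hydrogenolysis of its tetra-O-benzyl ether (the four resorcinol OH groups protected, the ring B phenol free).
2. Tetrabenzyl ether ← both aryl–CH2 bonds made in one flask: a ketone homoenolate (β-carbon of the ketone as nucleophile), released from 1-arylcyclopropanol by palladium, is arylated twice by a dibromo diaryl ether.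
3. Cyclopropanol ← Kulinkovich reaction on benzyl-protected methyl 2,4-dihydroxybenzoate.
4. Dibromo diaryl ether ← SNAr of 4-bromo-2-methoxyphenol on 4-bromo-2-fluorobenzaldehyde, then Dakin-type oxidation of CHO to OH.
5. No ring is built: all four benzene rings are bought. The diaryl ether is made first, then both C3 ketone chains together; the only ring formed is the transient cyclopropane, which is opened in the key step.

## Route

**Step 1**
Reactants: 1 4-bromo-2-methoxyphenol; 2 4-bromo-2-fluorobenzaldehyde
Product: 3 4-bromo-2-(4-bromo-2-methoxyphenoxy)benzaldehyde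
Conditions: K2CO3, DMF, 110 °C
Reagents that add atoms: none
Why: Nucleophilic aromatic substitution (SNAr) in which the potassium phenoxide of 1 displaces the fluoride activated by the ortho formyl group, while both aryl bromides are left untouched.

**Step 2**
Reactants: 3 4-bromo-2-(4-bromo-2-methoxyphenoxy)benzaldehyde
Product: 5 4-bromo-2-(4-bromo-2-methoxyphenoxy)phenol, via aryl formate 4 (not isolated)
Conditions: mCPBA, CH2Cl2, 0 °C to rt; then K2CO3 (cat.), MeOH, rt
Reagents that add atoms: mCPBA, OOC(=O)c1cccc(Cl)c1
Why: Baeyer–Villiger oxidation of the aldehyde in the Dakin sense, in which the ring bearing the ortho aryloxy donor migrates to oxygen to give formate 4, which methanolysis cleaves to the phenol without affecting the bromides or the methyl ether.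

**Step 3**
Reactants: 6 methyl 2,4-dihydroxybenzoate
Product: 7 methyl 2,4-bis(benzyloxy)benzoate
Conditions: BnBr (2.5 equiv), K2CO3, DMF, 70 °C
Reagents that add atoms: benzyl bromide, BrCc1ccccc1
Why: Twofold Williamson etherification (SN2 on benzyl bromide), run warm because the 2-OH is hydrogen-bonded to the ester, with benzyl chosen because it survives the Grignard/titanium and palladium steps and leaves at the end by hydrogenolysis.

**Step 4**
Reactants: 7 methyl 2,4-bis(benzyloxy)benzoate
Product: 8 1-[2,4-bis(benzyloxy)phenyl]cyclopropan-1-ol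
Conditions: EtMgBr (2.8 equiv, slow addition), Ti(OiPr)4 (0.2 equiv), THF, 0 °C to rt; then H2O, filter through Celite
Reagents that add atoms: ethylmagnesium bromide, CC[Mg]Br
Why: Kulinkovich cyclopropanation, in which EtMgBr and Ti(OiPr)4 form a titanacyclopropane that acts as a 1,2-dicarbanion and adds twice to the ester carbonyl with loss of methoxide, the benzyl ethers being inert.

**Step 5 (key step)**
Reactants: 5 4-bromo-2-(4-bromo-2-methoxyphenoxy)phenol; 8 1-[2,4-bis(benzyloxy)phenyl]cyclopropan-1-ol (2.6 equiv)
Product: 10 1-[2,4-bis(benzyloxy)phenyl]-3-[3-[4-[3-[2,4-bis(benzyloxy)phenyl]-3-oxopropyl]-2-methoxyphenoxy]-4-hydroxyphenyl]propan-1-one, via mono-coupled bromo ketone 9 (not isolated)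
Conditions: Pd(OAc)2 (10 mol%), XPhos (20 mol%), Cs2CO3 (4 equiv), toluene, 80 °C
Reagents that add atoms: none
Why: Palladium-catalysed ring-opening cross-coupling of a cyclopropanol with an aryl bromide, run twice in one flask: each C–Br bond adds oxidatively to zerovalent palladium, bromide is exchanged for the cyclopropanolate, strain-driven β-carbon elimination gives a divalent palladium ketone homoenolate, and reductive elimination forms the aryl–CH2 bond, which the bulky biaryl phosphine makes faster than β-hydride elimination to the enone; the free phenol is carried as its cesium phenoxide, and the twofold use on a free-phenol dibromide is the untested part.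

**Step 6**
Reactants: 10 tetra-O-benzyl verbenachalcone (full name as in step 5)
Product: 11 verbenachalcone, 1-(2,4-dihydroxyphenyl)-3-[3-[4-[3-(2,4-dihydroxyphenyl)-3-oxopropyl]-2-methoxyphenoxy]-4-hydroxyphenyl]propan-1-one
Conditions: H2 (1 atm), Pd/C (10 wt% palladium on carbon), EtOAc/MeOH, rt, stopped after uptake of 4 equiv H2
Reagents that add atoms: none
Why: Catalytic hydrogenolysis of the four benzyl aryl ethers, under which the electron-rich aryl ketones (hydrogen-bonded to the freed 2-OH), the diaryl ether and the methyl ether are not reduced at 1 atm.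

## Compound list

1 | 4-bromo-2-methoxyphenol | COc1cc(Br)ccc1O | starting material
2 | 4-bromo-2-fluorobenzaldehyde | O=Cc1ccc(Br)cc1F | starting material
3 | 4-bromo-2-(4-bromo-2-methoxyphenoxy)benzaldehyde | COc1cc(Br)ccc1Oc1cc(Br)ccc1C=O | intermediate
4 | 4-bromo-2-(4-bromo-2-methoxyphenoxy)phenyl formate | COc1cc(Br)ccc1Oc1cc(Br)ccc1OC=O | intermediate (not isolated)
5 | 4-bromo-2-(4-bromo-2-methoxyphenoxy)phenol | COc1cc(Br)ccc1Oc1cc(Br)ccc1O | intermediate
6 | methyl 2,4-dihydroxybenzoate | COC(=O)c1ccc(O)cc1O | starting material
7 | methyl 2,4-bis(benzyloxy)benzoate | COC(=O)c1ccc(OCc2ccccc2)cc1OCc1ccccc1 | intermediate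
8 | 1-[2,4-bis(benzyloxy)phenyl]cyclopropan-1-ol | OC1(CC1)c1ccc(OCc2ccccc2)cc1OCc1ccccc1 | intermediate
9 | 1-[2,4-bis(benzyloxy)phenyl]-3-[4-(5-bromo-2-hydroxyphenoxy)-3-methoxyphenyl]propan-1-one | COc1cc(CCC(=O)c2ccc(OCc3ccccc3)cc2OCc2ccccc2)ccc1Oc1cc(Br)ccc1O | intermediate (not isolated)
10 | 1-[2,4-bis(benzyloxy)phenyl]-3-[3-[4-[3-[2,4-bis(benzyloxy)phenyl]-3-oxopropyl]-2-methoxyphenoxy]-4-hydroxyphenyl]propan-1-one | COc1cc(CCC(=O)c2ccc(OCc3ccccc3)cc2OCc2ccccc2)ccc1Oc1cc(CCC(=O)c2ccc(OCc3ccccc3)cc2OCc2ccccc2)ccc1O | intermediate
11 | verbenachalcone | COc1cc(CCC(=O)c2ccc(O)cc2O)ccc1Oc1cc(CCC(=O)c2ccc(O)cc2O)ccc1O | target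

## Summary

Total step count: 6.
Longest linear sequence: 4 steps (steps 1, 2, 5, 6 from compound 1; equally steps 3, 4, 5, 6 from compound 6).

**Three steps most likely to fail**

Step 5 (twofold homoenolate arylation). The risks are slow oxidative addition at the phenoxide-bearing ring, β-hydride elimination to the aryl vinyl ketone, and base-induced opening of 8 to the propiophenone. The fallback sets out from 5 and keeps the homoenolate idea but at the ester level. Twofold Negishi coupling of 5 with (3-ethoxy-3-oxopropyl)zinc bromide (3.5 equiv, Pd(OAc)2, SPhos, THF, 50 °C) gives the diester ethyl 3-[3-[4-(3-ethoxy-3-oxopropyl)-2-methoxyphenoxy]-4-hydroxyphenyl]propanoate F1. LiOH in THF/H2O then gives the diacid 3-[3-[4-(2-carboxyethyl)-2-methoxyphenoxy]-4-hydroxyphenyl]propanoic acid F2. Heating F2 with excess resorcinol in BF3·OEt2 at 85 °C (Friedel–Crafts C-acylation at C4 of resorcinol, both acid groups) gives the target directly. The fallback comes back to the route at 11 and needs neither 8 nor 10.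

Step 4 (Kulinkovich reaction on an electron-rich, ortho-alkoxy aryl ester). The risks are sluggish ligand exchange and simple ethyl addition to the ester. The fallback sets out from 7 and builds the cyclopropanol from two one-carbon units instead of one two-carbon unit. Chloromethyllithium made in the flask (ICH2Cl, MeLi·LiBr, THF, −78 °C, cold acidic quench) converts 7 into the chloromethyl ketone 1-[2,4-bis(benzyloxy)phenyl]-2-chloroethan-1-one F3. Sm metal and CH2I2 in THF then reduce F3 to its samarium enolate and cyclopropanate it with the samarium carbenoid. The fallback comes back to the route at 8.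

Step 2 (Dakin-type oxidation). The risk is hydride migration, which would give the benzoic acid instead of the formate because the migrating ring carries only an aryloxy donor and a para bromide. The fallback sets out from 1 and puts the oxygen in through nitrogen. SNAr of 1 with 4-bromo-2-fluoro-1-nitrobenzene (K2CO3, DMF, 60 °C) gives 4-bromo-1-(5-bromo-2-nitrophenoxy)-2-methoxybenzene F4. Fe powder and NH4Cl in EtOH/H2O at 70 °C reduce the nitro group without touching the bromides and give 4-bromo-2-(4-bromo-2-methoxyphenoxy)aniline F5. Diazotisation (NaNO2, aq. H2SO4, 0 °C) followed by hydroxylation of the diazonium salt with Cu2O and Cu(NO3)2 in water gives the phenol. The fallback comes back to the route at 5.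

## Further compounds

F1 | step 5 | ethyl 3-[3-[4-(3-ethoxy-3-oxopropyl)-2-methoxyphenoxy]-4-hydroxyphenyl]propanoate | COc1cc(CCC(=O)OCC)ccc1Oc1cc(CCC(=O)OCC)ccc1O
F2 | step 5 | 3-[3-[4-(2-carboxyethyl)-2-methoxyphenoxy]-4-hydroxyphenyl]propanoic acid | COc1cc(CCC(=O)O)ccc1Oc1cc(CCC(=O)O)ccc1O
F3 | step 4 | 1-[2,4-bis(benzyloxy)phenyl]-2-chloroethan-1-one | O=C(CCl)c1ccc(OCc2ccccc2)cc1OCc1ccccc1
F4 | step 2 | 4-bromo-1-(5-bromo-2-nitrophenoxy)-2-methoxybenzene | COc1cc(Br)ccc1Oc1cc(Br)ccc1[N+](=O)[O-]
F5 | step 2 | 4-bromo-2-(4-bromo-2-methoxyphenoxy)aniline | COc1cc(Br)ccc1Oc1cc(Br)ccc1N
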